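**Strategy**

The butenolide (O–C12(=O)–C11=C7–C6, germacranolide numbering) is the cyclised form of a 2,3-allenoic acid, HO2C12–C11=C7=C6H, whose terminus C6 is also allylic to C4=C5. Iodolactonisation of the axially chiral open-chain acid 20 forms the O–C6 bond, converts the allene axis into the C6 stereocentre and leaves iodine on C7, all in one operation. The acid carries C10 from (R)-citramalic acid, the C1 ketone, the (E)-C4=C5 alkene and a masked C8 aldehyde; its axis comes from a (6S)-propargylic mesylate by anti-SN2' carbonylation. The C7 iodide later closes the ten-membered ring onto C8 (Nozaki–Hiyama–Kishi).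

Key step: step 13

**Remarks on the chemistry**

- Numbering: C1 ketone, C4=C5 ring alkene, C6 lactone carbinol, C7=C11 butenolide alkene, C8 methacrylate carbinol, C10 acetoxy carbon, C12 lactone carbonyl, C13 acetoxymethyl carbon. The target is (6R,8S,10R).
- Step 11: the (R,R)-ProPhenol antipode is assumed to deliver the alkynyl group to the aldehyde face that gives the (6S)-alcohol; if the sense is opposite, the commercial (S,S)-ligand is used instead.

**Route**

Step 1
Reactants: 1 (R)-citramalic acid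
Product: 2 2-[(4R)-2,2,4-trimethyl-5-oxo-1,3-dioxolan-4-yl]acetic acid
Conditions: 2,2-dimethoxypropane, PPTS (cat.), CH2Cl2, rt
Reagents that add atoms: 2,2-dimethoxypropane, COC(C)(C)OC
Why: Acid-catalysed acetalisation of an α-hydroxy acid ties the tertiary OH and its neighbouring carboxyl into the five-membered dioxolanone and leaves the CH2CO2H arm free; the C10 stereocentre comes from the chiral pool and is not touched.

Step 2
Reactants: 2 2-[(4R)-2,2,4-trimethyl-5-oxo-1,3-dioxolan-4-yl]acetic acid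
Product: 4 (3R)-3-hydroxy-3-methyloxolan-2-one, via hydroxyethyl dioxolanone 3 (not isolated)
Conditions: BH3·SMe2, THF, 0 °C to rt; MeOH quench; then TsOH (cat.), CH2Cl2, rt
Reagents that add atoms: none
Why: Borane reduces the free carboxylic acid chemoselectively in the presence of the dioxolanone, and acid-catalysed transacylation then expels acetone and closes the γ-lactone.

Step 3
Reactants: 4 (3R)-3-hydroxy-3-methyloxolan-2-one
Product: 5 (2R)-2,4-dihydroxy-N-methoxy-N,2-dimethylbutanamide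
Conditions: MeNH(OMe)·HCl, i-PrMgCl, THF, −20 to 0 °C
Reagents that add atoms: N,O-dimethylhydroxylamine hydrochloride, CNOC.Cl
Why: Weinreb aminolysis of a lactone by the magnesium amide opens the ring to the hydroxy Weinreb amide, which is silylated at once to prevent relactonisation.

Step 4
Reactants: 5 (2R)-2,4-dihydroxy-N-methoxy-N,2-dimethylbutanamide
Product: 6 (2R)-N-methoxy-N,2-dimethyl-2,4-bis[(triethylsilyl)oxy]butanamide
Conditions: TESOTf, 2,6-lutidine, CH2Cl2, −78 to 0 °C
Reagents that add atoms: triethylsilyl trifluoromethanesulfonate, CC[Si](CC)(CC)OS(=O)(=O)C(F)(F)F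
Why: Silyl triflate with 2,6-lutidine silylates both the primary and the hindered tertiary hydroxyl (silyl ether protection).

Step 5
Reactants: 7 tert-butyl(but-3-yn-1-yloxy)dimethylsilane
Product: 9 (2E)-5-[(tert-butyldimethylsilyl)oxy]-3-methylpent-2-en-1-ol, via alkenyl dimethylalane 8 (not isolated)
Conditions: AlMe3, Cp2ZrCl2 (cat.), CH2Cl2, 0 °C to rt; then n-BuLi, THF, −78 °C; (CH2O)n, rt
Reagents that add atoms: trimethylaluminium, C[Al](C)C; paraformaldehyde (as formaldehyde), C=O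
Why: Negishi carboalumination adds Me and Al syn across the terminal alkyne with methyl on the internal carbon, and the derived alanate traps formaldehyde with retention, which fixes the (E)-C4=C5 geometry.

Step 6
Reactants: 9 (2E)-5-[(tert-butyldimethylsilyl)oxy]-3-methylpent-2-en-1-ol
Product: 10 tert-butyl{[(3E)-5-[(4-methoxybenzyl)oxy]-3-methylpent-3-en-1-yl]oxy}dimethylsilane
Conditions: NaH, PMBCl, TBAI (cat.), THF/DMF, 0 °C to rt
Reagents that add atoms: 4-methoxybenzyl chloride, COc1ccc(CCl)cc1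
Why: Williamson etherification of the allylic alkoxide gives a PMB ether that can later be removed oxidatively beside silyl ethers.

Step 7
Reactants: 10 tert-butyl{[(3E)-5-[(4-methoxybenzyl)oxy]-3-methylpent-3-en-1-yl]oxy}dimethylsilane
Product: 11 (3E)-5-[(4-methoxybenzyl)oxy]-3-methylpent-3-en-1-ol
Conditions: TBAF, THF, 0 °C to rt
Reagents that add atoms: none
Why: Fluoride-mediated desilylation frees the primary alcohol and leaves the PMB ether intact.

Step 8
Reactants: 11 (3E)-5-[(4-methoxybenzyl)oxy]-3-methylpent-3-en-1-ol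
Product: 12 1-({[(2E)-5-iodo-3-methylpent-2-en-1-yl]oxy}methyl)-4-methoxybenzene
Conditions: I2, PPh3, imidazole, CH2Cl2, 0 °C
Reagents that add atoms: iodine, II
Why: Appel-type iodination converts the primary homoallylic alcohol into the iodide without touching the trisubstituted alkene.

Step 9
Reactants: 12 1-({[(2E)-5-iodo-3-methylpent-2-en-1-yl]oxy}methyl)-4-methoxybenzene; 6 (2R)-N-methoxy-N,2-dimethyl-2,4-bis[(triethylsilyl)oxy]butanamide
Product: 14 (3R,7E)-9-[(4-methoxybenzyl)oxy]-3,7-dimethyl-1,3-bis[(triethylsilyl)oxy]non-7-en-4-one, via homoallylic organolithium 13 (not isolated)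
Conditions: t-BuLi (2.1 equiv), Et2O, −78 °C; then 6, −78 to −20 °C; NH4Cl
Reagents that add atoms: tert-butyllithium, [Li]C(C)(C)C (lithium of 13 only)
Why: Iodine–lithium exchange followed by Weinreb ketone synthesis forms the C1–C2 bond, the chelated tetrahedral intermediate preventing over-addition.

Step 10
Reactants: 14 (3R,7E)-9-[(4-methoxybenzyl)oxy]-3,7-dimethyl-1,3-bis[(triethylsilyl)oxy]non-7-en-4-one
Product: 16 (2E,7R)-3,7-dimethyl-6-oxo-7,9-bis[(triethylsilyl)oxy]non-2-enal, via allylic alcohol 15 (not isolated)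
Conditions: DDQ, CH2Cl2/pH 7 buffer, 0 °C; filter; then MnO2, CH2Cl2, rt
Reagents that add atoms: none
Why: Buffered DDQ cleavage of the PMB ether spares the triethylsilyl ethers, and MnO2 oxidises the allylic alcohol to the enal with the (E)-geometry retained.

Step 11
Reactants: 16 (2E,7R)-3,7-dimethyl-6-oxo-7,9-bis[(triethylsilyl)oxy]non-2-enal; 17 tert-butyldimethyl(prop-2-yn-1-yloxy)silane
Product: 18 (4S,5E,10R)-1-[(tert-butyldimethylsilyl)oxy]-4-hydroxy-6,10-dimethyl-10,12-bis[(triethylsilyl)oxy]dodec-5-en-2-yn-9-one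
Conditions: Me2Zn, (R,R)-ProPhenol (20 mol%), Ph3PO (40 mol%), toluene, 4 °C
Reagents that add atoms: none
Why: Zinc–ProPhenol-catalysed asymmetric alkynylation of an enal; the zinc acetylide adds to the aldehyde only (the hindered C1 ketone is inert) and the catalyst controls the face, setting C6 as (S).

Step 12
Reactants: 18 (4S,5E,10R)-1-[(tert-butyldimethylsilyl)oxy]-4-hydroxy-6,10-dimethyl-10,12-bis[(triethylsilyl)oxy]dodec-5-en-2-yn-9-one
Product: 20 (Ra,5E,10R)-2-{[(tert-butyldimethylsilyl)oxy]methyl}-6,10-dimethyl-9-oxo-10,12-bis[(triethylsilyl)oxy]dodeca-2,3,5-trienoic acid, via propargylic mesylate 19 (not isolated)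
Conditions: MsCl, Et3N, CH2Cl2, −78 °C; cold work-up; then Pd(PPh3)4 (5 mol%), CO (1 atm), THF/H2O, 0 °C to rt
Reagents that add atoms: methanesulfonyl chloride, CS(=O)(=O)Cl (in 19 only); carbon monoxide, [C-]#[O+]; water, O
Why: Pd(0) displaces the mesylate in an anti-SN2' sense to an allenylpalladium species that inserts CO and is hydrolysed (hydroxycarbonylation of a propargylic mesylate), so the (6S)-centre is transferred to the (Ra)-allene axis.

Step 13
Reactants: 20 (Ra,5E,10R)-2-{[(tert-butyldimethylsilyl)oxy]methyl}-6,10-dimethyl-9-oxo-10,12-bis[(triethylsilyl)oxy]dodeca-2,3,5-trienoic acid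
Product: 21 (5R)-3-{[(tert-butyldimethylsilyl)oxy]methyl}-5-[(1E,6R)-2,6-dimethyl-5-oxo-6,8-bis[(triethylsilyl)oxy]oct-1-en-1-yl]-4-iodofuran-2(5H)-one
Conditions: I2, NaHCO3, MeCN, −20 °C, dark; Na2S2O3
Reagents that add atoms: iodine, II
Why: Iodine engages the C6=C7 π-bond of the allene on the face away from the carboxyl group while the carboxylate oxygen adds to C6 from its own side (anti oxy-iodination), giving the β-iodobutenolide. The closest known reaction type is the iodolactonisation of optically active 4-monosubstituted 2,3-allenoic acids to 4-iodofuran-2(5H)-ones. The butenolide closes in the 5-endo mode at the sp2 terminus C6, which is easy here because the attacked π-orbital lies in the plane of the forming ring. C6 is the only new stereocentre and is fixed by the allene axis: the oxygen can reach C6 only from the C12 side, so the (Ra)-axis should give (6R), a net inversion relative to the mesylate carbon. The step needs chemoselectivity for the allene over the C4=C5 alkene and a closed iodonium rather than a free C4–C6 allyl cation; the tethered carboxylate, the bicarbonate buffer and the low temperature are meant to secure both. The C7–I bond is the handle for ring closure in step 15.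

Step 14
Reactants: 21 (5R)-3-{[(tert-butyldimethylsilyl)oxy]methyl}-5-[(1E,6R)-2,6-dimethyl-5-oxo-6,8-bis[(triethylsilyl)oxy]oct-1-en-1-yl]-4-iodofuran-2(5H)-one
Product: 22 (3R,7E)-8-[(2R)-4-{[(tert-butyldimethylsilyl)oxy]methyl}-3-iodo-5-oxo-2,5-dihydrofuran-2-yl]-3,7-dimethyl-4-oxo-3-[(triethylsilyl)oxy]oct-7-enal
Conditions: (COCl)2, DMSO, CH2Cl2, −78 to −40 °C; i-Pr2NEt, −78 to −20 °C
Reagents that add atoms: none
Why: Under Swern conditions a primary triethylsilyl ether is cleaved and oxidised in the same pot to the aldehyde, while the tertiary TES and primary TBS ethers survive; the hindered base at low temperature protects the acidic C6–H.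

Step 15
Reactants: 22 (3R,7E)-8-[(2R)-4-{[(tert-butyldimethylsilyl)oxy]methyl}-3-iodo-5-oxo-2,5-dihydrofuran-2-yl]-3,7-dimethyl-4-oxo-3-[(triethylsilyl)oxy]oct-7-enal
Product: 23 (4S,6R,10E,11aR)-3-{[(tert-butyldimethylsilyl)oxy]methyl}-4-hydroxy-6,10-dimethyl-6-[(triethylsilyl)oxy]-4,5,8,9-tetrahydrocyclodeca[b]furan-2,7(6H,11aH)-dione
Conditions: CrCl2 (8 equiv), NiCl2 (0.1 equiv), degassed DMSO, rt, 2 mM, slow addition
Reagents that add atoms: none
Why: Nozaki–Hiyama–Kishi reaction: Ni(0) inserts into the C7–I bond, the alkenyl group passes to Cr(III) and adds to the aldehyde only (ketone, lactone and silyl ethers tolerated), closing the ten-membered ring at C7–C8 under high dilution; C8 is set under substrate control, and the transition state with C8–H eclipsing C7=C11 toward C13 and the chain approaching anti to the C6 substituent is expected to give (8S).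

Step 16
Reactants: 23 (4S,6R,10E,11aR)-3-{[(tert-butyldimethylsilyl)oxy]methyl}-4-hydroxy-6,10-dimethyl-6-[(triethylsilyl)oxy]-4,5,8,9-tetrahydrocyclodeca[b]furan-2,7(6H,11aH)-dione
Product: 24 (4S,6R,10E,11aR)-3-{[(tert-butyldimethylsilyl)oxy]methyl}-6,10-dimethyl-2,7-dioxo-6-[(triethylsilyl)oxy]-2,4,5,6,7,8,9,11a-octahydrocyclodeca[b]furan-4-yl 2-methylprop-2-enoate
Conditions: methacrylic anhydride, DMAP, Et3N, BHT (trace), CH2Cl2, 0 °C to rt
Reagents that add atoms: methacrylic anhydride, C=C(C)C(=O)OC(=O)C(C)=C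
Why: DMAP-catalysed acylation esterifies the only free hydroxyl (C8) with retention of configuration.

Step 17
Reactants: 24 (4S,6R,10E,11aR)-3-{[(tert-butyldimethylsilyl)oxy]methyl}-6,10-dimethyl-2,7-dioxo-6-[(triethylsilyl)oxy]-2,4,5,6,7,8,9,11a-octahydrocyclodeca[b]furan-4-yl 2-methylprop-2-enoate
Product: 25 (4S,6R,10E,11aR)-6-hydroxy-3-(hydroxymethyl)-6,10-dimethyl-2,7-dioxo-2,4,5,6,7,8,9,11a-octahydrocyclodeca[b]furan-4-yl 2-methylprop-2-enoate
Conditions: HF·pyridine, pyridine, THF, 0 °C to rt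
Reagents that add atoms: none
Why: Buffered HF removes the primary TBS and the tertiary TES ether in one operation without touching the methacrylate or the butenolide (fluoride desilylation under non-basic conditions).

Step 18
Reactants: 25 (4S,6R,10E,11aR)-6-hydroxy-3-(hydroxymethyl)-6,10-dimethyl-2,7-dioxo-2,4,5,6,7,8,9,11a-octahydrocyclodeca[b]furan-4-yl 2-methylprop-2-enoate
Product: 26 (4S,6R,10E,11aR)-6-acetoxy-3-(acetoxymethyl)-6,10-dimethyl-2,7-dioxo-2,4,5,6,7,8,9,11a-octahydrocyclodeca[b]furan-4-yl 2-methylprop-2-enoate (target)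
Conditions: Ac2O, DMAP, Et3N, CH2Cl2, rt
Reagents that add atoms: acetic anhydride, CC(=O)OC(C)=O
Why: DMAP-catalysed acetylation esterifies the primary allylic C13–OH and, more slowly, the tertiary α-ketol C10–OH, completing the target without affecting any stereocentre.

**Compound list**

1 | (R)-citramalic acid, (2R)-2-hydroxy-2-methylbutanedioic acid | C[C@@](O)(CC(=O)O)C(=O)O | starting material
2 | 2-[(4R)-2,2,4-trimethyl-5-oxo-1,3-dioxolan-4-yl]acetic acid | CC1(C)O[C@](C)(CC(=O)O)C(=O)O1 | intermediate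
3 | (5R)-5-(2-hydroxyethyl)-2,2,5-trimethyl-1,3-dioxolan-4-one (hydroxyethyl dioxolanone) | CC1(C)O[C@](C)(CCO)C(=O)O1 | intermediate
4 | (3R)-3-hydroxy-3-methyloxolan-2-one | C[C@@]1(O)CCOC1=O | intermediate
5 | (2R)-2,4-dihydroxy-N-methoxy-N,2-dimethylbutanamide | OCC[C@@](C)(O)C(=O)N(C)OC | intermediate
6 | (2R)-N-methoxy-N,2-dimethyl-2,4-bis[(triethylsilyl)oxy]butanamide | CC[Si](CC)(CC)OCC[C@@](C)(O[Si](CC)(CC)CC)C(=O)N(C)OC | intermediate
7 | tert-butyl(but-3-yn-1-yloxy)dimethylsilane | C#CCCO[Si](C)(C)C(C)(C)C | starting material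
8 | {(1E)-4-[(tert-butyldimethylsilyl)oxy]-2-methylbut-1-en-1-yl}dimethylalane (alkenyl dimethylalane) | C[Al](C)/C=C(\C)CCO[Si](C)(C)C(C)(C)C | intermediate
9 | (2E)-5-[(tert-butyldimethylsilyl)oxy]-3-methylpent-2-en-1-ol | OC/C=C(\C)CCO[Si](C)(C)C(C)(C)C | intermediate
10 | tert-butyl{[(3E)-5-[(4-methoxybenzyl)oxy]-3-methylpent-3-en-1-yl]oxy}dimethylsilane | COc1ccc(COC/C=C(\C)CCO[Si](C)(C)C(C)(C)C)cc1 | intermediate
11 | (3E)-5-[(4-methoxybenzyl)oxy]-3-methylpent-3-en-1-ol | COc1ccc(COC/C=C(\C)CCO)cc1 | intermediate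
12 | 1-({[(2E)-5-iodo-3-methylpent-2-en-1-yl]oxy}methyl)-4-methoxybenzene | COc1ccc(COC/C=C(\C)CCI)cc1 | intermediate
13 | {(3E)-5-[(4-methoxybenzyl)oxy]-3-methylpent-3-en-1-yl}lithium (homoallylic organolithium) | [Li]CC/C(C)=C/COCc1ccc(OC)cc1 | intermediate
14 | (3R,7E)-9-[(4-methoxybenzyl)oxy]-3,7-dimethyl-1,3-bis[(triethylsilyl)oxy]non-7-en-4-one | CC[Si](CC)(CC)OCC[C@@](C)(O[Si](CC)(CC)CC)C(=O)CC/C(C)=C/COCc1ccc(OC)cc1 | intermediate
15 | (3R,7E)-9-hydroxy-3,7-dimethyl-1,3-bis[(triethylsilyl)oxy]non-7-en-4-one (allylic alcohol) | CC[Si](CC)(CC)OCC[C@@](C)(O[Si](CC)(CC)CC)C(=O)CC/C(C)=C/CO | intermediate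
16 | (2E,7R)-3,7-dimethyl-6-oxo-7,9-bis[(triethylsilyl)oxy]non-2-enal | CC[Si](CC)(CC)OCC[C@@](C)(O[Si](CC)(CC)CC)C(=O)CC/C(C)=C/C=O | intermediate
17 | tert-butyldimethyl(prop-2-yn-1-yloxy)silane | C#CCO[Si](C)(C)C(C)(C)C | starting material
18 | (4S,5E,10R)-1-[(tert-butyldimethylsilyl)oxy]-4-hydroxy-6,10-dimethyl-10,12-bis[(triethylsilyl)oxy]dodec-5-en-2-yn-9-one | CC[Si](CC)(CC)OCC[C@@](C)(O[Si](CC)(CC)CC)C(=O)CC/C(C)=C/[C@H](O)C#CCO[Si](C)(C)C(C)(C)C | intermediate
19 | (4S,5E,10R)-1-[(tert-butyldimethylsilyl)oxy]-6,10-dimethyl-9-oxo-10,12-bis[(triethylsilyl)oxy]dodec-5-en-2-yn-4-yl methanesulfonate (propargylic mesylate) | CC[Si](CC)(CC)OCC[C@@](C)(O[Si](CC)(CC)CC)C(=O)CC/C(C)=C/[C@H](OS(C)(=O)=O)C#CCO[Si](C)(C)C(C)(C)C | intermediate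
20 | (Ra,5E,10R)-2-{[(tert-butyldimethylsilyl)oxy]methyl}-6,10-dimethyl-9-oxo-10,12-bis[(triethylsilyl)oxy]dodeca-2,3,5-trienoic acid; allene axis Ra (= M) | OC(=O)C(CO[Si](C)(C)C(C)(C)C)=[C@]=C([H])/C=C(C)/CCC(=O)[C@](C)(O[Si](CC)(CC)CC)CCO[Si](CC)(CC)CC | intermediate
21 | (5R)-3-{[(tert-butyldimethylsilyl)oxy]methyl}-5-[(1E,6R)-2,6-dimethyl-5-oxo-6,8-bis[(triethylsilyl)oxy]oct-1-en-1-yl]-4-iodofuran-2(5H)-one | CC[Si](CC)(CC)OCC[C@@](C)(O[Si](CC)(CC)CC)C(=O)CC/C(C)=C/[C@H]1OC(=O)C(CO[Si](C)(C)C(C)(C)C)=C1I | intermediate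
22 | (3R,7E)-8-[(2R)-4-{[(tert-butyldimethylsilyl)oxy]methyl}-3-iodo-5-oxo-2,5-dihydrofuran-2-yl]-3,7-dimethyl-4-oxo-3-[(triethylsilyl)oxy]oct-7-enal | O=CC[C@@](C)(O[Si](CC)(CC)CC)C(=O)CC/C(C)=C/[C@H]1OC(=O)C(CO[Si](C)(C)C(C)(C)C)=C1I | intermediate
23 | (4S,6R,10E,11aR)-3-{[(tert-butyldimethylsilyl)oxy]methyl}-4-hydroxy-6,10-dimethyl-6-[(triethylsilyl)oxy]-4,5,8,9-tetrahydrocyclodeca[b]furan-2,7(6H,11aH)-dione (8S-alcohol) | O[C@H]1C[C@@](C)(O[Si](CC)(CC)CC)C(=O)CC/C(C)=C/[C@H]2OC(=O)C(CO[Si](C)(C)C(C)(C)C)=C12 | intermediate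
24 | (4S,6R,10E,11aR)-3-{[(tert-butyldimethylsilyl)oxy]methyl}-6,10-dimethyl-2,7-dioxo-6-[(triethylsilyl)oxy]-2,4,5,6,7,8,9,11a-octahydrocyclodeca[b]furan-4-yl 2-methylprop-2-enoate | C=C(C)C(=O)O[C@H]1C[C@@](C)(O[Si](CC)(CC)CC)C(=O)CC/C(C)=C/[C@H]2OC(=O)C(CO[Si](C)(C)C(C)(C)C)=C12 | intermediate
25 | (4S,6R,10E,11aR)-6-hydroxy-3-(hydroxymethyl)-6,10-dimethyl-2,7-dioxo-2,4,5,6,7,8,9,11a-octahydrocyclodeca[b]furan-4-yl 2-methylprop-2-enoate | C=C(C)C(=O)O[C@H]1C[C@@](C)(O)C(=O)CC/C(C)=C/[C@H]2OC(=O)C(CO)=C12 | intermediate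
26 | (4S,6R,10E,11aR)-6-acetoxy-3-(acetoxymethyl)-6,10-dimethyl-2,7-dioxo-2,4,5,6,7,8,9,11a-octahydrocyclodeca[b]furan-4-yl 2-methylprop-2-enoate (CNP0115165.1) | C=C(C)C(=O)O[C@H]1C[C@@](C)(OC(C)=O)C(=O)CC/C(C)=C/[C@H]2OC(=O)C(COC(C)=O)=C12 | target

**Totals**

Total step count: 18.
Longest linear sequence: 14 steps (steps 1–4 and 9–18, or equally steps 5–8 and 9–18).

**Three steps most likely to fail**

1. Step 13 (iodolactonisation). The iodonium may open to a delocalised C4–C6 allyl cation, which would lose the axis information and erode the configuration at C6, and iodine may also attack the electron-rich C4=C5 alkene. The fallback sets out from 20 and comes back at 23. Copper(II) bromide in aqueous acetone would effect bromolactonisation within a copper carboxylate, so the halogen is delivered by the metal and not by a free halonium ion, giving the bromobutenolide F1. Direct Swern oxidation of its primary triethylsilyl ether would give the bromo aldehyde F2. Nickel/chromium-mediated ring closure of this alkenyl bromide would then give 23.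

2. Step 15 (Nozaki–Hiyama–Kishi ring closure). The facial selectivity at C8 is under remote substrate control only and may be poor or opposite, and intermolecular coupling competes with ten-membered ring formation. The fallback sets out from 22 and comes back at 24. If the ring closure delivers mainly the C8 epimer, the (8R)-alcohol F3, this would be esterified with methacrylic acid under Mitsunobu conditions (PPh3, DIAD, THF, 0 °C). The inversion at C8 would give the (8S)-methacrylate 24 directly.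

3. Step 12 (mesylation and hydroxycarbonylation). The mesylate is both allylic and propargylic and may ionise or undergo 1,3-transposition before palladium arrives, and the allenylpalladium intermediate may racemise. The fallback sets out from 18 and comes back at 20. The alcohol would be converted into the isolable methyl carbonate F4 (methyl chloroformate, pyridine, CH2Cl2, 0 °C). Palladium-catalysed methoxycarbonylation under neutral conditions (Pd2(dba)3·CHCl3, PPh3, CO, MeOH, rt) would give the methyl allenoate F5. Saponification (LiOH, THF/H2O, 0 °C) would then give 20.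

**Further compounds**

F1 | step 13 | (5R)-4-bromo-3-{[(tert-butyldimethylsilyl)oxy]methyl}-5-[(1E,6R)-2,6-dimethyl-5-oxo-6,8-bis[(triethylsilyl)oxy]oct-1-en-1-yl]furan-2(5H)-one | CC[Si](CC)(CC)OCC[C@@](C)(O[Si](CC)(CC)CC)C(=O)CC/C(C)=C/[C@H]1OC(=O)C(CO[Si](C)(C)C(C)(C)C)=C1Br
F2 | step 13 | (3R,7E)-8-[(2R)-3-bromo-4-{[(tert-butyldimethylsilyl)oxy]methyl}-5-oxo-2,5-dihydrofuran-2-yl]-3,7-dimethyl-4-oxo-3-[(triethylsilyl)oxy]oct-7-enal | O=CC[C@@](C)(O[Si](CC)(CC)CC)C(=O)CC/C(C)=C/[C@H]1OC(=O)C(CO[Si](C)(C)C(C)(C)C)=C1Br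
F3 | step 15 | (4R,6R,10E,11aR)-3-{[(tert-butyldimethylsilyl)oxy]methyl}-4-hydroxy-6,10-dimethyl-6-[(triethylsilyl)oxy]-4,5,8,9-tetrahydrocyclodeca[b]furan-2,7(6H,11aH)-dione (8R-alcohol) | O[C@@H]1C[C@@](C)(O[Si](CC)(CC)CC)C(=O)CC/C(C)=C/[C@H]2OC(=O)C(CO[Si](C)(C)C(C)(C)C)=C12
F4 | step 12 | (4S,5E,10R)-1-[(tert-butyldimethylsilyl)oxy]-6,10-dimethyl-9-oxo-10,12-bis[(triethylsilyl)oxy]dodec-5-en-2-yn-4-yl methyl carbonate | CC[Si](CC)(CC)OCC[C@@](C)(O[Si](CC)(CC)CC)C(=O)CC/C(C)=C/[C@H](OC(=O)OC)C#CCO[Si](C)(C)C(C)(C)C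
F5 | step 12 | methyl (Ra,5E,10R)-2-{[(tert-butyldimethylsilyl)oxy]methyl}-6,10-dimethyl-9-oxo-10,12-bis[(triethylsilyl)oxy]dodeca-2,3,5-trienoate | COC(=O)C(CO[Si](C)(C)C(C)(C)C)=[C@]=C([H])/C=C(C)/CCC(=O)[C@](C)(O[Si](CC)(CC)CC)CCO[Si](CC)(CC)CC
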